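**Retrosynthetic overview**

1. Target 31 comes from MOM-quinone 30 by acetal hydrolysis, and 30 from the hexasubstituted arene 29 by oxidative demethylation. The only ring, the six-membered quinone carbocycle, is carried from the first compound as a benzene ring, so no ring is formed.
2. The strategy rests on the benzylic C1' methylene on ring carbon C6 together with the E-configured C2'=C3' alkene bearing the C3' methyl group. This unit is cut into benzylic chloride 12 (fragment 1), terminal alkyne 26 (fragment 2) and a methyl group from Me3Al (27).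
3. Fragment 1 (12) comes from 2,4,5-trimethoxytoluene (1): hydroxylation between the two methoxy groups, MOM protection, bromination, formylation, reduction, chlorination.
4. Fragment 2 (26) comes from geranylfarnesyl bromide 22 and silylpropyne 23. Bromide 22 comes from farnesyl sulfone 17 and 8-bromogeranyl acetate 15 by sulfone alkylation and desulfonylation, so the four inner E alkenes arrive ready-made from terpene blocks.

Key step: step 15

Remark: (2E,6E)-farnesyl bromide is taken as a commercial material (otherwise made from (2E,6E)-farnesol with PBr3). The side chain is numbered C1' (on the ring) to C24'. Ring locants follow ubiquinone numbering: C1 and C4 carbonyls, C2 OMe, C3 OH, C5 CH3, C6 side chain.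

**Route**

Step 1
Reactants: 1 2,4,5-trimethoxytoluene
Product: 4 2,3,6-trimethoxy-5-methylphenol, via aryllithium 2 (not isolated), via lithium aryltrimethoxyborate 3 (not isolated)
Conditions: n-BuLi, TMEDA, THF, 0 °C; B(OMe)3, −78 °C → rt; H2O2, AcOH, 0 °C
Reagents that add atoms: n-butyllithium, [Li]CCCC (lithium of 2 and 3); trimethyl borate, COB(OC)OC (boron and methoxy groups of 3); hydrogen peroxide, OO (hydroxyl oxygen of 4)
Why: Directed ortho-lithiation should occur at the one ring hydrogen flanked by two methoxy groups, and borylation followed by peroxide oxidation of the aryl borate (1,2-shift of the aryl group from boron to oxygen) turns the C–Li bond into C–OH.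

Step 2
Reactants: 4 2,3,6-trimethoxy-5-methylphenol
Product: 5 1,2,4-trimethoxy-3-(methoxymethoxy)-5-methylbenzene
Conditions: MOMCl, i-Pr2NEt, CH2Cl2, 0 °C → rt
Reagents that add atoms: chloromethyl methyl ether, COCCl
Why: O-alkylation of the phenol with the reactive α-chloro ether gives the MOM acetal, which should withstand the organolithium, hydride and organoaluminium reagents used later and can be removed by mild acid at the end.

Step 3
Reactants: 5 1,2,4-trimethoxy-3-(methoxymethoxy)-5-methylbenzene
Product: 6 1-bromo-2,3,5-trimethoxy-4-(methoxymethoxy)-6-methylbenzene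
Conditions: NBS, dry MeCN, 0 °C → rt, dark
Reagents that add atoms: N-bromosuccinimide, O=C1CCC(=O)N1Br
Why: Electrophilic aromatic bromination can only take place at the single remaining ring hydrogen of the electron-rich arene, and the neutral, non-radical conditions spare the acetal and the benzylic methyl group.

Step 4
Reactants: 6 1-bromo-2,3,5-trimethoxy-4-(methoxymethoxy)-6-methylbenzene
Product: 9 2,3,5-trimethoxy-4-(methoxymethoxy)-6-methylbenzaldehyde, via aryllithium 7 (not isolated), via lithium hemiaminal alkoxide 8 (not isolated)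
Conditions: n-BuLi, THF, −78 °C; DMF, −78 °C → 0 °C; H2O
Reagents that add atoms: n-butyllithium, [Li]CCCC (lithium of 7 and 8); N,N-dimethylformamide, CN(C)C=O (formyl group of 9, and the NMe2 group of 8)
Why: Bromine–lithium exchange at −78 °C is faster than any deprotonation, and the aryllithium adds to DMF to give a hemiaminal alkoxide that releases the aldehyde on aqueous work-up (Bouveault-type formylation).

Step 5
Reactants: 9 2,3,5-trimethoxy-4-(methoxymethoxy)-6-methylbenzaldehyde
Product: 10 [2,3,5-trimethoxy-4-(methoxymethoxy)-6-methylphenyl]methanol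
Conditions: NaBH4, MeOH, 0 °C
Reagents that add atoms: none
Why: Hydride reduction of the aryl aldehyde by NaBH4 is chemoselective and leaves the acetal and the aryl ethers untouched.

Step 6
Reactants: 10 [2,3,5-trimethoxy-4-(methoxymethoxy)-6-methylphenyl]methanol
Product: 12 1-(chloromethyl)-2,3,5-trimethoxy-4-(methoxymethoxy)-6-methylbenzene (fragment 1), via benzylic mesylate 11 (not isolated)
Conditions: MsCl, Et3N, LiCl, THF, 0 °C → rt
Reagents that add atoms: methanesulfonyl chloride, CS(=O)(=O)Cl (mesyl group of 11); lithium chloride, [Li+].[Cl-] (chlorine of 12)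
Why: The alcohol is mesylated and the benzylic mesylate, activated by the ortho and para alkoxy groups, is displaced in the same flask by chloride under basic conditions that keep the MOM acetal intact (Collington–Meyers-type chlorination).

Step 7
Reactants: 13 geranyl acetate
Product: 14 (2E,6E)-8-hydroxy-3,7-dimethylocta-2,6-dien-1-yl acetate
Conditions: SeO2 (cat.), t-BuOOH, salicylic acid (cat.), CH2Cl2, rt, stopped before over-oxidation
Reagents that add atoms: selenium dioxide, O=[Se]=O (delivers the oxygen, catalytic); tert-butyl hydroperoxide, CC(C)(C)OO (terminal oxygen source)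
Why: Selenium dioxide allylic oxidation (ene reaction then 2,3-sigmatropic shift, Sharpless catalytic variant) attacks the more electron-rich distal alkene at its E methyl group and should give the E allylic alcohol, while the 2E alkene is deactivated by the allylic acetate.

Step 8
Reactants: 14 (2E,6E)-8-hydroxy-3,7-dimethylocta-2,6-dien-1-yl acetate
Product: 15 (2E,6E)-8-bromo-3,7-dimethylocta-2,6-dien-1-yl acetate
Conditions: CBr4, PPh3, CH2Cl2, 0 °C
Reagents that add atoms: carbon tetrabromide, BrC(Br)(Br)Br
Why: Appel bromination replaces the primary allylic hydroxyl by SN2 displacement of the oxyphosphonium group under neutral conditions, without allylic transposition or loss of E geometry.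

Step 9
Reactants: 16 (2E,6E)-farnesyl bromide
Product: 17 {[(2E,6E)-3,7,11-trimethyldodeca-2,6,10-trien-1-yl]sulfonyl}benzene (farnesyl phenyl sulfone)
Conditions: PhSO2Na, DMF, rt
Reagents that add atoms: sodium benzenesulfinate, [Na+].[O-]S(=O)c1ccccc1
Why: S-alkylation of the ambident sulfinate by the primary allylic bromide (SN2) gives the allylic sulfone with both E alkenes retained.

Step 10
Reactants: 17 farnesyl phenyl sulfone; 15 (2E,6E)-8-bromo-3,7-dimethylocta-2,6-dien-1-yl acetate
Product: 19 (2E,6E,10E,14E)-3,7,11,15,19-pentamethyl-9-(phenylsulfonyl)icosa-2,6,10,14,18-pentaen-1-yl acetate (racemic at C9), via lithiated sulfone 18 (not isolated)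
Conditions: n-BuLi, THF/DMPU, −78 °C; then 15, −78 °C → −40 °C
Reagents that add atoms: n-butyllithium, [Li]CCCC (lithium of 18)
Why: The sulfone-stabilised allylic carbanion reacts at its α-carbon with the primary allylic bromide at −78 °C (Biellmann/Julia-type sulfone alkylation) much faster than it attacks the acetate; the C9 centre is formed racemic and is erased in step 11.

Step 11
Reactants: 19 (2E,6E,10E,14E)-3,7,11,15,19-pentamethyl-9-(phenylsulfonyl)icosa-2,6,10,14,18-pentaen-1-yl acetate
Product: 21 (2E,6E,10E,14E)-3,7,11,15,19-pentamethylicosa-2,6,10,14,18-pentaen-1-ol (geranylfarnesol), via lithium alkoxide 20 (not isolated)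
Conditions: LiEt3BH (excess), THF, 0 °C; then PdCl2(dppp) (cat.), 0 °C → rt; H2O
Reagents that add atoms: lithium triethylborohydride, [Li+].CC[BH-](CC)CC (lithium of 20 only; otherwise hydride)
Why: The borohydride first reduces the acetate to the lithium alkoxide, which zerovalent palladium cannot ionise; palladium-catalysed hydride substitution of the allylic sulfone (π-allyl complex, hydride delivered to the less substituted terminus under the dppp ligand) then replaces C–S by C–H and should leave the 10E alkene in place and in its geometry.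

Step 12
Reactants: 21 geranylfarnesol
Product: 22 (2E,6E,10E,14E)-1-bromo-3,7,11,15,19-pentamethylicosa-2,6,10,14,18-pentaene (geranylfarnesyl bromide)
Conditions: PBr3, Et2O, −10 °C → 0 °C
Reagents that add atoms: phosphorus tribromide, BrP(Br)Br
Why: The primary allylic alcohol is converted through a phosphite ester that bromide displaces in SN2 fashion at low temperature, the standard bromination of prenols, with the 2E geometry retained.

Step 13
Reactants: 23 1-(trimethylsilyl)propyne; 22 geranylfarnesyl bromide
Product: 25 trimethyl[(5E,9E,13E,17E)-6,10,14,18,22-pentamethyltricosa-5,9,13,17,21-pentaen-1-yn-1-yl]silane, via lithiated silylpropyne 24 (not isolated)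
Conditions: n-BuLi, THF, −20 °C; then 22, −78 °C → −20 °C
Reagents that add atoms: n-butyllithium, [Li]CCCC (lithium of 24)
Why: Lithiated 1-(trimethylsilyl)propyne reacts at its propargylic carbon, the silyl group blocking the allenyl terminus, and displaces the primary allylic bromide directly (SN2) at low temperature, which adds three carbons without disturbing the E alkenes.

Step 14
Reactants: 25 the trimethylsilyl enyne
Product: 26 (5E,9E,13E,17E)-6,10,14,18,22-pentamethyltricosa-5,9,13,17,21-pentaen-1-yne (fragment 2)
Conditions: K2CO3, MeOH/THF, rt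
Reagents that add atoms: none
Why: Methoxide-mediated protodesilylation of the alkynylsilane frees the terminal alkyne and touches nothing else in the hydrocarbon.

Step 15
Reactants: 26 fragment 2; 27 trimethylaluminium; 12 fragment 1
Product: 29 1-[(2E,6E,10E,14E,18E)-3,7,11,15,19,23-hexamethyltetracosa-2,6,10,14,18,22-hexaen-1-yl]-2,3,5-trimethoxy-4-(methoxymethoxy)-6-methylbenzene, via alkenylalane 28 (not isolated)
Conditions: Me3Al, Cp2ZrCl2 (cat.), ClCH2CH2Cl, 0 °C → rt; volatiles removed in vacuo; then 12, Ni(PPh3)4 (cat.), THF, 0 °C → rt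
Reagents that add atoms: trimethylaluminium (27), C[Al](C)C (C3' methyl of 29, and the AlMe2 group of 28)
Why: In the zirconium-catalysed carboalumination (Negishi methylalumination) the Me3Al/Cp2ZrCl2 pair adds methyl and aluminium syn across the terminal alkyne of 26, methyl to the internal carbon (new C3'–CH3 bond) and aluminium to the terminal carbon, so that alane 28 carries the E geometry at C2'=C3'; the five trisubstituted alkenes do not react. After the change to THF, Ni(PPh3)4 (zerovalent nickel) inserts into the benzylic C–Cl bond of 12, the alkenyl group passes from aluminium to nickel with retention, and reductive elimination forms the C1'–C2' bond; the closest known reaction type is the nickel-catalysed cross-coupling of alkenylalanes with benzylic chlorides. No ring closes and no stereocentre forms; the one stereochemical element created, the C2'=C3' alkene, is fixed by the syn addition and by retention in the transmetalation. The step needs methyl delivery to the internal alkyne carbon, which the terminal alkyne with its unbranched propargylic CH2 secures, and sp3–sp2 coupling without transposition, which is secured because a benzylic electrophile has no allylic terminus. Removing free Me3Al before 12 is added, and running the coupling in THF, should keep the MOM acetal and the benzylic chloride away from strong Lewis acid.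

Step 16
Reactants: 29 the coupled arene
Product: 30 2-[(2E,6E,10E,14E,18E)-3,7,11,15,19,23-hexamethyltetracosa-2,6,10,14,18,22-hexaen-1-yl]-6-methoxy-5-(methoxymethoxy)-3-methylcyclohexa-2,5-diene-1,4-dione
Conditions: (NH4)2Ce(NO3)6, MeCN/CH2Cl2/H2O, 0 °C, short reaction time
Reagents that add atoms: water, O (both quinone oxygens)
Why: Oxidative demethylation by tetravalent cerium (two one-electron oxidations of the arene, attack of water at the two para methoxy-bearing carbons, loss of two methanol) converts the only para-dioxygenated pair of the ring into the 1,4-quinone, and brief exposure at 0 °C should leave the isolated trisubstituted alkenes untouched.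

Step 17
Reactants: 30 the MOM-protected quinone
Product: 31 3-demethylubiquinone-6, 2-[(2E,6E,10E,14E,18E)-3,7,11,15,19,23-hexamethyltetracosa-2,6,10,14,18,22-hexaen-1-yl]-5-hydroxy-6-methoxy-3-methylcyclohexa-2,5-diene-1,4-dione
Conditions: 1 M aq. HCl, THF, rt
Reagents that add atoms: none
Why: In the quinone the MOM group is the acetal of a vinylogous carboxylic acid, so dilute aqueous acid hydrolyses it through an oxocarbenium ion at room temperature, too mildly to protonate the chain alkenes; water instead of an alcohol excludes exchange of the hydroxyl for an alkoxy group.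

**Compound list**

1 | 2,4,5-trimethoxytoluene | COc1cc(OC)c(OC)cc1C | starting material
2 | (2,3,6-trimethoxy-5-methylphenyl)lithium | [Li]c1c(OC)c(C)cc(OC)c1OC | intermediate (not isolated)
3 | lithium trimethoxy(2,3,6-trimethoxy-5-methylphenyl)borate | [Li+].CO[B-](OC)(OC)c1c(OC)c(C)cc(OC)c1OC | intermediate (not isolated)
4 | 2,3,6-trimethoxy-5-methylphenol | COc1cc(C)c(OC)c(O)c1OC | intermediate
5 | 1,2,4-trimethoxy-3-(methoxymethoxy)-5-methylbenzene | COCOc1c(OC)c(C)cc(OC)c1OC | intermediate
6 | 1-bromo-2,3,5-trimethoxy-4-(methoxymethoxy)-6-methylbenzene | COCOc1c(OC)c(C)c(Br)c(OC)c1OC | intermediate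
7 | [2,3,5-trimethoxy-4-(methoxymethoxy)-6-methylphenyl]lithium | [Li]c1c(C)c(OC)c(OCOC)c(OC)c1OC | intermediate (not isolated)
8 | lithium (dimethylamino)[2,3,5-trimethoxy-4-(methoxymethoxy)-6-methylphenyl]methanolate (racemic) | [Li]OC(N(C)C)c1c(C)c(OC)c(OCOC)c(OC)c1OC | intermediate (not isolated)
9 | 2,3,5-trimethoxy-4-(methoxymethoxy)-6-methylbenzaldehyde | COCOc1c(OC)c(C)c(C=O)c(OC)c1OC | intermediate
10 | [2,3,5-trimethoxy-4-(methoxymethoxy)-6-methylphenyl]methanol | COCOc1c(OC)c(C)c(CO)c(OC)c1OC | intermediate
11 | [2,3,5-trimethoxy-4-(methoxymethoxy)-6-methylphenyl]methyl methanesulfonate | COCOc1c(OC)c(C)c(COS(C)(=O)=O)c(OC)c1OC | intermediate (not isolated)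
12 | 1-(chloromethyl)-2,3,5-trimethoxy-4-(methoxymethoxy)-6-methylbenzene (fragment 1) | COc1c(OC)c(OCOC)c(OC)c(C)c1CCl | intermediate
13 | geranyl acetate | CC(=O)OC/C=C(\C)CCC=C(C)C | starting material
14 | (2E,6E)-8-hydroxy-3,7-dimethylocta-2,6-dien-1-yl acetate | CC(=O)OC/C=C(\C)CC/C=C(\C)CO | intermediate
15 | (2E,6E)-8-bromo-3,7-dimethylocta-2,6-dien-1-yl acetate | CC(=O)OC/C=C(\C)CC/C=C(\C)CBr | intermediate
16 | (2E,6E)-farnesyl bromide | BrC/C=C(\C)CC/C=C(\C)CCC=C(C)C | starting material
17 | {[(2E,6E)-3,7,11-trimethyldodeca-2,6,10-trien-1-yl]sulfonyl}benzene | O=S(=O)(C/C=C(\C)CC/C=C(\C)CCC=C(C)C)c1ccccc1 | intermediate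
18 | [(2E,6E)-3,7,11-trimethyl-1-(phenylsulfonyl)dodeca-2,6,10-trien-1-yl]lithium | [Li]C(/C=C(\C)CC/C=C(\C)CCC=C(C)C)S(=O)(=O)c1ccccc1 | intermediate (not isolated)
19 | (2E,6E,10E,14E)-3,7,11,15,19-pentamethyl-9-(phenylsulfonyl)icosa-2,6,10,14,18-pentaen-1-yl acetate (racemic at C9) | CC(=O)OC/C=C(\C)CC/C=C(\C)CC(/C=C(\C)CC/C=C(\C)CCC=C(C)C)S(=O)(=O)c1ccccc1 | intermediate
20 | lithium (2E,6E,10E,14E)-3,7,11,15,19-pentamethyl-9-(phenylsulfonyl)icosa-2,6,10,14,18-pentaen-1-olate (racemic at C9) | [Li]OC/C=C(\C)CC/C=C(\C)CC(/C=C(\C)CC/C=C(\C)CCC=C(C)C)S(=O)(=O)c1ccccc1 | intermediate (not isolated)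
21 | (2E,6E,10E,14E)-3,7,11,15,19-pentamethylicosa-2,6,10,14,18-pentaen-1-ol (geranylfarnesol) | OC/C=C(\C)CC/C=C(\C)CC/C=C(\C)CC/C=C(\C)CCC=C(C)C | intermediate
22 | (2E,6E,10E,14E)-1-bromo-3,7,11,15,19-pentamethylicosa-2,6,10,14,18-pentaene | BrC/C=C(\C)CC/C=C(\C)CC/C=C(\C)CC/C=C(\C)CCC=C(C)C | intermediate
23 | 1-(trimethylsilyl)propyne | CC#C[Si](C)(C)C | starting material
24 | [3-(trimethylsilyl)prop-2-yn-1-yl]lithium | [Li]CC#C[Si](C)(C)C | intermediate (not isolated)
25 | trimethyl[(5E,9E,13E,17E)-6,10,14,18,22-pentamethyltricosa-5,9,13,17,21-pentaen-1-yn-1-yl]silane | C[Si](C)(C)C#CCC/C=C(\C)CC/C=C(\C)CC/C=C(\C)CC/C=C(\C)CCC=C(C)C | intermediate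
26 | (5E,9E,13E,17E)-6,10,14,18,22-pentamethyltricosa-5,9,13,17,21-pentaen-1-yne (fragment 2) | C#CCC/C=C(\C)CC/C=C(\C)CC/C=C(\C)CC/C=C(\C)CCC=C(C)C | intermediate
27 | trimethylaluminium | C[Al](C)C | starting material
28 | dimethyl[(1E,5E,9E,13E,17E)-2,6,10,14,18,22-hexamethyltricosa-1,5,9,13,17,21-hexaen-1-yl]alumane | C[Al](C)/C=C(\C)CC/C=C(\C)CC/C=C(\C)CC/C=C(\C)CC/C=C(\C)CCC=C(C)C | intermediate (not isolated)
29 | 1-[(2E,6E,10E,14E,18E)-3,7,11,15,19,23-hexamethyltetracosa-2,6,10,14,18,22-hexaen-1-yl]-2,3,5-trimethoxy-4-(methoxymethoxy)-6-methylbenzene | COc1c(OC)c(OCOC)c(OC)c(C)c1C/C=C(\C)CC/C=C(\C)CC/C=C(\C)CC/C=C(\C)CC/C=C(\C)CCC=C(C)C | intermediate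
30 | 2-[(2E,6E,10E,14E,18E)-3,7,11,15,19,23-hexamethyltetracosa-2,6,10,14,18,22-hexaen-1-yl]-6-methoxy-5-(methoxymethoxy)-3-methylcyclohexa-2,5-diene-1,4-dione | COCOC1=C(OC)C(=O)C(C/C=C(\C)CC/C=C(\C)CC/C=C(\C)CC/C=C(\C)CC/C=C(\C)CCC=C(C)C)=C(C)C1=O | intermediate
31 | 3-demethylubiquinone-6 | COC1=C(O)C(=O)C(C)=C(C/C=C(\C)CC/C=C(\C)CC/C=C(\C)CC/C=C(\C)CC/C=C(\C)CCC=C(C)C)C1=O | target

**Step count**

Total steps: 17. Longest linear sequence: 10 steps (geranyl acetate 13 through steps 7, 8, 10, 11, 12, 13, 14, 15, 16, 17). The arene branch from 1 is 9 steps to the target.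

**Steps most likely to fail, with fallbacks**

Step 15. The aluminium species may act as Lewis acids on the MOM acetal or ionise the electron-rich benzylic chloride (Friedel–Crafts-type self-condensation). Alkenyl transfer from aluminium to nickel may also be slow enough for benzylic homocoupling to compete. The fallback reverses the polarity and takes aluminium out of the coupling. It sets out from alane 28 (made from 26 as in step 15) and from chloride 12. Alane 28 is quenched with I2 in THF at −30 °C to give (1E,5E,9E,13E,17E)-1-iodo-2,6,10,14,18,22-hexamethyltricosa-1,5,9,13,17,21-hexaene F1, with the geometry retained. Chloride 12 is treated with zinc dust and LiCl in THF to give chloro{[2,3,5-trimethoxy-4-(methoxymethoxy)-6-methylphenyl]methyl}zinc F2. Negishi coupling of F1 with F2 under Pd(PPh3)4 (zerovalent palladium) in THF at rt comes back to the route at 29.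

Step 16. The acidic oxidant may strip the MOM group before the ring is oxidised, after which the free phenol could steer the oxidation towards ortho-quinones. The six chain alkenes may also suffer oxidative attack. The fallback moves the oxidation ahead of the coupling, so that the polyene never meets the cerium reagent. It sets out from chloride 12, which is oxidised with (NH4)2Ce(NO3)6 in MeCN/H2O at 0 °C to 2-(chloromethyl)-6-methoxy-5-(methoxymethoxy)-3-methylcyclohexa-2,5-diene-1,4-dione F3. This chloromethyl quinone is coupled with alane 28 (from 26 and 27 as in step 15) under Ni(PPh3)4 (zerovalent nickel) in THF, a known coupling of alkenylalanes with chloromethyl benzoquinones, and the route is rejoined at 30.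

Step 11. Hydride may be delivered to the more substituted allyl terminus, or the alkene may migrate. If ester reduction is incomplete when the palladium is added, ionisation of the allylic acetate would lead to deoxygenation. The fallback separates the two events and cleaves the C–S bond by electron transfer instead of through a π-allyl palladium hydride. It sets out from 19, which is deacetylated with K2CO3 in MeOH to (2E,6E,10E,14E)-3,7,11,15,19-pentamethyl-9-(phenylsulfonyl)icosa-2,6,10,14,18-pentaen-1-ol F4. The free alcohol is then desulfonylated with lithium in ethylamine at −78 °C (dissolving-metal reduction of the allylic sulfone), which comes back to the route at 21.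

**Further compounds**

F1 | step 15 | (1E,5E,9E,13E,17E)-1-iodo-2,6,10,14,18,22-hexamethyltricosa-1,5,9,13,17,21-hexaene | I/C=C(\C)CC/C=C(\C)CC/C=C(\C)CC/C=C(\C)CC/C=C(\C)CCC=C(C)C
F2 | step 15 | chloro{[2,3,5-trimethoxy-4-(methoxymethoxy)-6-methylphenyl]methyl}zinc | COc1c(OC)c(OCOC)c(OC)c(C)c1C[Zn]Cl
F3 | step 16 | 2-(chloromethyl)-6-methoxy-5-(methoxymethoxy)-3-methylcyclohexa-2,5-diene-1,4-dione | COCOC1=C(OC)C(=O)C(CCl)=C(C)C1=O
F4 | step 11 | (2E,6E,10E,14E)-3,7,11,15,19-pentamethyl-9-(phenylsulfonyl)icosa-2,6,10,14,18-pentaen-1-ol (racemic at C9) | OC/C=C(\C)CC/C=C(\C)CC(/C=C(\C)CC/C=C(\C)CCC=C(C)C)S(=O)(=O)c1ccccc1
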